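The whole route rests on disconnecting both bonds to the C5′ carbonyl carbon (chain numbered from benzylic C1′ to C15′). C5′ is bonded on one side to the allylic C4′H2 next to the C2′=C3′ olefin and on the other to vinylic C6′ of the C6′=C7′ olefin, so this carbon can be brought in as carbon monoxide between an allyl and an alkenyl partner. A single palladium-catalysed three-component coupling should unite the aryl-bearing C1′–C4′ (E)-allylic chloride, CO and the C6′–C15′ (E)-alkenylstannane, making C4′–C5′ and C5′–C6′ with the ketone at its final oxidation level. No ring is closed; the benzene ring is a silyl-protected spectator. The stannane already holds the C12′ ketone and (R)-C11′, drawn from (S)-3-bromo-2-methylpropan-1-ol.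

Key step: step 14

Remark on the chemistry: C11′ is (R). The CH2Br carbon of the chiral building block becomes C10′ and its CH2OH carbon becomes C12′, so (S)-3-bromo-2-methylpropan-1-ol (commercial) is the required enantiomer. It corresponds to methyl (S)-3-hydroxy-2-methylpropanoate when the ester carbon ends as C10′; the (R)-ester used in that sense would give (S)-C11′.

Step 1
Reactants: 1 4-methoxy-2-methylphenol; 2 prenyl bromide (1-bromo-3-methylbut-2-ene)
Product: 4 4-methoxy-2-methyl-6-(3-methylbut-2-en-1-yl)phenol, via sodium phenoxide 3 (not isolated)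
Conditions: NaH, toluene, 0 °C → rt; then 2, rt
Reagents that add atoms: none
Why: Ortho-C-allylation of a phenoxide: in toluene the sodium phenoxide is a tight, poorly solvated ion pair that is alkylated at carbon in preference to oxygen, and C6 is the only ortho position that can rearomatise because C2 carries the methyl group and C4 the methoxy group.

Step 2
Reactants: 4 4-methoxy-2-methyl-6-(3-methylbut-2-en-1-yl)phenol
Product: 5 tert-butyl[4-methoxy-2-methyl-6-(3-methylbut-2-en-1-yl)phenoxy]dimethylsilane
Conditions: TBSCl, imidazole, DMF, rt → 40 °C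
Reagents that add atoms: tert-butyldimethylsilyl chloride (TBSCl), CC(C)(C)[Si](C)(C)Cl
Why: Imidazole-promoted silyl ether formation masks the phenol oxygen, which would otherwise attack the allyl unit and close a chroman or dihydrobenzofuran ring in steps 3, 4 and 14.

Step 3
Reactants: 5 tert-butyl[4-methoxy-2-methyl-6-(3-methylbut-2-en-1-yl)phenoxy]dimethylsilane
Product: 6 (2E)-4-{2-[(tert-butyldimethylsilyl)oxy]-5-methoxy-3-methylphenyl}-2-methylbut-2-en-1-ol
Conditions: SeO2 (0.3 equiv), t-BuOOH, CH2Cl2, 0 °C → rt
Reagents that add atoms: tert-butyl hydroperoxide, CC(C)(C)OO; selenium dioxide (catalytic oxygen carrier), O=[Se]=O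
Why: Catalytic Riley allylic oxidation: the ene reaction takes place at the disubstituted C3′ end of the trisubstituted olefin and the following [2,3]-sigmatropic shift puts oxygen on the methyl group trans to C1′, which should give the (E)-allylic alcohol and leave the benzylic C1′H2 alone.

Step 4
Reactants: 6 (2E)-4-{2-[(tert-butyldimethylsilyl)oxy]-5-methoxy-3-methylphenyl}-2-methylbut-2-en-1-ol
Product: 7 tert-butyl{2-[(2E)-4-chloro-3-methylbut-2-en-1-yl]-4-methoxy-6-methylphenoxy}dimethylsilane
Conditions: NCS, Me2S, CH2Cl2, −20 → 0 °C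
Reagents that add atoms: N-chlorosuccinimide, O=C1CCC(=O)N1Cl
Why: Corey–Kim chlorination: the alcohol is activated as an alkoxysulfonium ion and chloride displaces it at the primary carbon without allylic transposition, so the (E) geometry is kept and the cold, neutral medium spares the aryl silyl ether.

Step 5
Reactants: 8 (S)-3-bromo-2-methylpropan-1-ol
Product: 9 (S)-(3-bromo-2-methylpropoxy)(tert-butyl)dimethylsilane
Conditions: TBSCl, imidazole, CH2Cl2, 0 °C → rt
Reagents that add atoms: tert-butyldimethylsilyl chloride (TBSCl), CC(C)(C)[Si](C)(C)Cl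
Why: Standard silylation of the primary alcohol keeps it from quenching the Grignard reagent of step 6; the stereocentre is not involved and stays (S).

Step 6
Reactants: 9 (S)-(3-bromo-2-methylpropoxy)(tert-butyl)dimethylsilane; 10 4-bromo-1-(trimethylsilyl)but-1-yne
Product: 12 tert-butyldimethyl{[(2R)-2-methyl-7-(trimethylsilyl)hept-6-yn-1-yl]oxy}silane, via Grignard reagent 11 (not isolated)
Conditions: 10, Mg, THF, rt; then 9, Li2CuCl4 (5 mol %), NMP, THF, 0 °C → rt
Reagents that add atoms: none
Why: Copper-catalysed alkyl–alkyl cross-coupling of a Grignard reagent with a primary bromide (Kochi–Schlosser coupling) forms C9′–C10′; the stereocentre is one carbon away from the reacting CH2Br and is untouched, its descriptor changing from (S) to (R) only because the ligand priorities change.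

Step 7
Reactants: 12 tert-butyldimethyl{[(2R)-2-methyl-7-(trimethylsilyl)hept-6-yn-1-yl]oxy}silane
Product: 13 (2R)-2-methylhept-6-yn-1-ol
Conditions: Bu4NF (2.5 equiv), THF, 0 °C → rt
Reagents that add atoms: none
Why: Fluoride-induced desilylation cleaves the Si–O bond of the silyl ether and the C(sp)–Si bond of the alkynylsilane in one operation, which should give the free alkynol needed for carbometalation.

Step 8
Reactants: 13 (2R)-2-methylhept-6-yn-1-ol
Product: 15 (2R,6E)-7-iodo-2,6-dimethylhept-6-en-1-ol, via alkenylalane 14 (not isolated)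
Conditions: AlMe3 (3 equiv), Cp2ZrCl2 (0.25 equiv), CH2Cl2, 0 °C → rt; then I2, THF, −30 → 0 °C
Reagents that add atoms: trimethylaluminium, C[Al](C)C; iodine, II
Why: Negishi zirconium-catalysed methylalumination adds Me–Al syn across the terminal alkyne with aluminium on the terminal carbon (the hydroxyl travels as its aluminium alkoxide), and iodinolysis of the C–Al bond with retention should give the (E)-iodoalkene with the C7′ methyl group in place.

Step 9
Reactants: 15 (2R,6E)-7-iodo-2,6-dimethylhept-6-en-1-ol
Product: 16 (2R,6E)-7-iodo-2,6-dimethylhept-6-enal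
Conditions: Dess–Martin periodinane, NaHCO3, CH2Cl2, 0 °C → rt
Reagents that add atoms: none
Why: Buffered Dess–Martin oxidation of the primary alcohol should stop at the aldehyde, leave the iodoalkene alone and not epimerise the α-stereocentre, provided the aldehyde is used at once.

Step 10
Reactants: 16 (2R,6E)-7-iodo-2,6-dimethylhept-6-enal
Product: 17 (5R,9E)-10-iodo-5,9-dimethyldeca-1,9-dien-4-ol (both C4 epimers)
Conditions: CH2=CHCH2MgBr, Et2O, −78 °C
Reagents that add atoms: allylmagnesium bromide, C=CC[Mg]Br
Why: Grignard addition to the aldehyde at low temperature: the symmetrical allyl nucleophile avoids the branched adducts that prenyl–metal reagents give, the iodoalkene does not exchange, and the new carbinol centre (C12′) need not be controlled because step 13 oxidises it.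

Step 11
Reactants: 17 (5R,9E)-10-iodo-5,9-dimethyldeca-1,9-dien-4-ol
Product: 18 (6R,10E)-11-iodo-2,6,10-trimethylundeca-2,10-dien-5-ol (both C5 epimers)
Conditions: 2-methylbut-2-ene (excess), second-generation Grubbs catalyst (H2IMes)(PCy3)Cl2Ru=CHPh (3 mol %), CH2Cl2, 35 °C
Reagents that add atoms: 2-methylbut-2-ene, CC=C(C)C
Why: Olefin cross-metathesis turns the terminal vinyl group into the trisubstituted C14′=C15′ olefin with loss of propene, the ruthenium carbene engaging only the monosubstituted alkene while the hindered trisubstituted iodoalkene stays out.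

Step 12
Reactants: 18 (6R,10E)-11-iodo-2,6,10-trimethylundeca-2,10-dien-5-ol
Product: 21 (6R,10E)-2,6,10-trimethyl-11-(tributylstannyl)undeca-2,10-dien-5-ol, via dilithio species 19 (not isolated), via bis-stannyl species 20 (not isolated)
Conditions: t-BuLi (3.2 equiv), Et2O, −78 °C; Bu3SnCl (2.2 equiv), −78 °C → rt; aq. NaHCO3
Reagents that add atoms: tributyltin chloride, CCCC[Sn](Cl)(CCCC)CCCC
Why: Lithium–iodine exchange (one equivalent of t-BuLi deprotonates the hydroxyl, one exchanges, one destroys t-BuI) gives the alkenyllithium with retention of the (E) geometry, Bu3SnCl traps carbon and oxygen, and the Sn–O bond is hydrolysed on work-up, so the alkenylstannane alcohol should result.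

Step 13
Reactants: 21 (6R,10E)-2,6,10-trimethyl-11-(tributylstannyl)undeca-2,10-dien-5-ol
Product: 22 (1E,6R)-2,6,10-trimethyl-1-(tributylstannyl)undeca-1,9-dien-7-one
Conditions: Dess–Martin periodinane, NaHCO3, CH2Cl2, 0 °C
Reagents that add atoms: none
Why: Buffered Dess–Martin oxidation of the homoallylic secondary alcohol gives the β,γ-unsaturated ketone without base or strong acid, so C13′H2 should not move into conjugation, C11′ should stay (R) and the acid-sensitive C–Sn bond should survive.

Step 14
Reactants: 7 tert-butyl{2-[(2E)-4-chloro-3-methylbut-2-en-1-yl]-4-methoxy-6-methylphenoxy}dimethylsilane; 22 (1E,6R)-2,6,10-trimethyl-1-(tributylstannyl)undeca-1,9-dien-7-one; 23 carbon monoxide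
Product: 24 (2E,6E,11R)-1-{2-[(tert-butyldimethylsilyl)oxy]-5-methoxy-3-methylphenyl}-3,7,11,15-tetramethylhexadeca-2,6,14-triene-5,12-dione
Conditions: Pd2(dba)3 (2.5 mol %), PPh3 (10 mol %), CO (3 atm), THF, 50 °C
Reagents that add atoms: none
Why: Oxidative addition of the C4′–Cl bond of 7 to zerovalent palladium (from Pd2(dba)3 and PPh3) should give a π-allyl chloride complex of divalent palladium, which under CO pressure reacts through its σ-form at the unhindered CH2 terminus (C4′) by migratory insertion to an acylpalladium species; transmetalation then moves the alkenyl group of 22 from tin to palladium without change of its (E) geometry, and reductive elimination joins C5′ to C6′ and regenerates the catalyst. The closest known reaction type is the carbonylative Stille coupling of allylic chlorides with alkenyltin reagents, an established route to allyl vinyl ketones. No ring is formed and no stereocentre is created, so C11′ (R) only has to survive, and the C2′=C3′ geometry is inherited from 7 because the syn-substituted π-allyl unit returns the (E)-olefin when palladium sits on C4′. Two selectivities are required: carbonylation at C4′ and not at the secondary, benzyl-flanked C2′ terminus, which the steric difference between the two allyl ends secures, and CO uptake before any direct allyl–alkenyl coupling, which about 3 atm of CO and the slow transmetalation of the β,β-disubstituted alkenylstannane secure. Since the medium contains neither base nor acid and stays near 50 °C, migration of the C2′=C3′ or C14′=C15′ double bonds into conjugation through C4′H2 or C13′H2 and epimerisation at C11′ are not expected, and butyl transfer from tin should not compete with alkenyl transfer.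

Step 15
Reactants: 24 (2E,6E,11R)-1-{2-[(tert-butyldimethylsilyl)oxy]-5-methoxy-3-methylphenyl}-3,7,11,15-tetramethylhexadeca-2,6,14-triene-5,12-dione
Product: 25 (2E,6E,11R)-1-(2-hydroxy-5-methoxy-3-methylphenyl)-3,7,11,15-tetramethylhexadeca-2,6,14-triene-5,12-dione (CNP0301021.2)
Conditions: Bu4NF, AcOH, THF, 0 °C
Reagents that add atoms: none
Why: Fluoride cleavage of the aryl silyl ether, with acetic acid present to protonate the phenoxide at once, leaves no base to move C4′H2 or C13′H2 into conjugation or to epimerise C11′ and no strong acid to close a chroman ring.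

Compound list
1 | 4-methoxy-2-methylphenol | COc1ccc(O)c(C)c1 | starting material
2 | prenyl bromide (1-bromo-3-methylbut-2-ene) | CC(C)=CCBr | starting material
3 | sodium 4-methoxy-2-methylphenolate | COc1ccc([O-])c(C)c1.[Na+] | intermediate (not isolated)
4 | 4-methoxy-2-methyl-6-(3-methylbut-2-en-1-yl)phenol | COc1cc(C)c(O)c(CC=C(C)C)c1 | intermediate
5 | tert-butyl[4-methoxy-2-methyl-6-(3-methylbut-2-en-1-yl)phenoxy]dimethylsilane | COc1cc(C)c(O[Si](C)(C)C(C)(C)C)c(CC=C(C)C)c1 | intermediate
6 | (2E)-4-{2-[(tert-butyldimethylsilyl)oxy]-5-methoxy-3-methylphenyl}-2-methylbut-2-en-1-ol | COc1cc(C)c(O[Si](C)(C)C(C)(C)C)c(C/C=C(\C)CO)c1 | intermediate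
7 | tert-butyl{2-[(2E)-4-chloro-3-methylbut-2-en-1-yl]-4-methoxy-6-methylphenoxy}dimethylsilane | COc1cc(C)c(O[Si](C)(C)C(C)(C)C)c(C/C=C(\C)CCl)c1 | intermediate
8 | (S)-3-bromo-2-methylpropan-1-ol | BrC[C@@H](C)CO | starting material
9 | (S)-(3-bromo-2-methylpropoxy)(tert-butyl)dimethylsilane | BrC[C@@H](C)CO[Si](C)(C)C(C)(C)C | intermediate
10 | 4-bromo-1-(trimethylsilyl)but-1-yne | C[Si](C)(C)C#CCCBr | starting material
11 | [4-(trimethylsilyl)but-3-yn-1-yl]magnesium bromide | C[Si](C)(C)C#CCC[Mg]Br | intermediate (not isolated)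
12 | tert-butyldimethyl{[(2R)-2-methyl-7-(trimethylsilyl)hept-6-yn-1-yl]oxy}silane | C[Si](C)(C)C#CCCC[C@@H](C)CO[Si](C)(C)C(C)(C)C | intermediate
13 | (2R)-2-methylhept-6-yn-1-ol | C#CCCC[C@@H](C)CO | intermediate
14 | dimethyl[(1E,6R)-7-(dimethylalumanyloxy)-2,6-dimethylhept-1-en-1-yl]alumane | C[Al](C)/C=C(\C)CCC[C@@H](C)CO[Al](C)C | intermediate (not isolated)
15 | (2R,6E)-7-iodo-2,6-dimethylhept-6-en-1-ol | I/C=C(\C)CCC[C@@H](C)CO | intermediate
16 | (2R,6E)-7-iodo-2,6-dimethylhept-6-enal | I/C=C(\C)CCC[C@@H](C)C=O | intermediate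
17 | (5R,9E)-10-iodo-5,9-dimethyldeca-1,9-dien-4-ol (both C4 epimers) | I/C=C(\C)CCC[C@@H](C)C(O)CC=C | intermediate
18 | (6R,10E)-11-iodo-2,6,10-trimethylundeca-2,10-dien-5-ol (both C5 epimers) | I/C=C(\C)CCC[C@@H](C)C(O)CC=C(C)C | intermediate
19 | lithium (6R,10E)-11-lithio-2,6,10-trimethylundeca-2,10-dien-5-olate | [Li]/C=C(\C)CCC[C@@H](C)C(O[Li])CC=C(C)C | intermediate (not isolated)
20 | tributyl{[(6R,10E)-2,6,10-trimethyl-11-(tributylstannyl)undeca-2,10-dien-5-yl]oxy}stannane | CCCC[Sn](CCCC)(CCCC)/C=C(\C)CCC[C@@H](C)C(O[Sn](CCCC)(CCCC)CCCC)CC=C(C)C | intermediate (not isolated)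
21 | (6R,10E)-2,6,10-trimethyl-11-(tributylstannyl)undeca-2,10-dien-5-ol (both C5 epimers) | CCCC[Sn](CCCC)(CCCC)/C=C(\C)CCC[C@@H](C)C(O)CC=C(C)C | intermediate
22 | (1E,6R)-2,6,10-trimethyl-1-(tributylstannyl)undeca-1,9-dien-7-one | CCCC[Sn](CCCC)(CCCC)/C=C(\C)CCC[C@@H](C)C(=O)CC=C(C)C | intermediate
23 | carbon monoxide | [C-]#[O+] | starting material
24 | (2E,6E,11R)-1-{2-[(tert-butyldimethylsilyl)oxy]-5-methoxy-3-methylphenyl}-3,7,11,15-tetramethylhexadeca-2,6,14-triene-5,12-dione | COc1cc(C)c(O[Si](C)(C)C(C)(C)C)c(C/C=C(\C)CC(=O)/C=C(\C)CCC[C@@H](C)C(=O)CC=C(C)C)c1 | intermediate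
25 | (2E,6E,11R)-1-(2-hydroxy-5-methoxy-3-methylphenyl)-3,7,11,15-tetramethylhexadeca-2,6,14-triene-5,12-dione | COc1cc(C)c(O)c(C/C=C(\C)CC(=O)/C=C(\C)CCC[C@@H](C)C(=O)CC=C(C)C)c1 | target

Total step count: 15 (steps 1–4 give chloride 7; steps 5–13 give stannane 22; steps 14 and 15 finish).
Longest linear sequence: 11 steps (steps 5–15, from 8 to 25).

Steps most likely to fail

1. Step 14. The risks are direct allyl–alkenyl coupling without CO uptake, loss of the C2′=C3′ geometry by syn–anti exchange in the allyl complex, sluggish tin-to-palladium transfer, and migration of the C2′=C3′ olefin into conjugation through C4′H2 during reaction or chromatography. The fallback builds the C5′ ketone stepwise by a Nozaki–Hiyama–Kishi addition; it sets out from chloride 7 and iodo alcohol 18 and comes back at 24. Chloride 7 would be alkylated with 2-lithio-1,3-dithiane (THF, −78 → −20 °C) to give 2-[(2E)-4-{2-[(tert-butyldimethylsilyl)oxy]-5-methoxy-3-methylphenyl}-2-methylbut-2-en-1-yl]-1,3-dithiane F1. Alkylative hydrolysis (MeI, CaCO3, aqueous MeCN) should unmask (3E)-5-{2-[(tert-butyldimethylsilyl)oxy]-5-methoxy-3-methylphenyl}-3-methylpent-3-enal F2, to be used crude. CrCl2 with catalytic NiCl2 in DMSO should add the iodoalkene of 18 to this aldehyde and give (2E,6E,11R)-1-{2-[(tert-butyldimethylsilyl)oxy]-5-methoxy-3-methylphenyl}-3,7,11,15-tetramethylhexadeca-2,6,14-triene-5,12-diol F3 as a mixture of carbinol epimers. An excess of Dess–Martin periodinane with NaHCO3 would then oxidise both carbinols to give 24.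

2. Step 1. The risks are alkylation at oxygen in competition with carbon and acid-triggered closure of the ortho-prenylphenol to a chroman during work-up. The fallback is an aromatic Claisen route from 1 back to 4. Copper-catalysed O-alkylation of 1 with 3-chloro-3-methylbut-1-yne (CuCl2 cat., DBU, MeCN, 0 °C) would give 4-methoxy-2-methyl-1-[(2-methylbut-3-yn-2-yl)oxy]benzene F4. Semihydrogenation (H2, Pd/CaCO3 poisoned with Pb(OAc)2, quinoline, EtOAc) would give 4-methoxy-2-methyl-1-[(2-methylbut-3-en-2-yl)oxy]benzene F5. Heating in N,N-diethylaniline at about 130 °C should trigger the [3,3]-sigmatropic rearrangement to the only free ortho position and give 4.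

3. Step 3. The risks are over-oxidation to the enal, incomplete conversion and competing oxidation at the benzylic carbon. The fallback cleaves and rebuilds the olefin, from 5 back to 6. Lemieux–Johnson cleavage (OsO4 cat., NaIO4, 2,6-lutidine, aqueous dioxane) would give {2-[(tert-butyldimethylsilyl)oxy]-5-methoxy-3-methylphenyl}acetaldehyde F6. Wittig olefination with ethyl 2-(triphenylphosphoranylidene)propanoate (CH2Cl2, rt) should give ethyl (2E)-4-{2-[(tert-butyldimethylsilyl)oxy]-5-methoxy-3-methylphenyl}-2-methylbut-2-enoate F7. Reduction with i-Bu2AlH (CH2Cl2, −78 °C) would give 6.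

Further compounds
F1 | step 14 | 2-[(2E)-4-{2-[(tert-butyldimethylsilyl)oxy]-5-methoxy-3-methylphenyl}-2-methylbut-2-en-1-yl]-1,3-dithiane | COc1cc(C)c(O[Si](C)(C)C(C)(C)C)c(C/C=C(\C)CC2SCCCS2)c1
F2 | step 14 | (3E)-5-{2-[(tert-butyldimethylsilyl)oxy]-5-methoxy-3-methylphenyl}-3-methylpent-3-enal | COc1cc(C)c(O[Si](C)(C)C(C)(C)C)c(C/C=C(\C)CC=O)c1
F3 | step 14 | (2E,6E,11R)-1-{2-[(tert-butyldimethylsilyl)oxy]-5-methoxy-3-methylphenyl}-3,7,11,15-tetramethylhexadeca-2,6,14-triene-5,12-diol | COc1cc(C)c(O[Si](C)(C)C(C)(C)C)c(C/C=C(\C)CC(O)/C=C(\C)CCC[C@@H](C)C(O)CC=C(C)C)c1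
F4 | step 1 | 4-methoxy-2-methyl-1-[(2-methylbut-3-yn-2-yl)oxy]benzene | COc1ccc(OC(C)(C)C#C)c(C)c1
F5 | step 1 | 4-methoxy-2-methyl-1-[(2-methylbut-3-en-2-yl)oxy]benzene | COc1ccc(OC(C)(C)C=C)c(C)c1
F6 | step 3 | {2-[(tert-butyldimethylsilyl)oxy]-5-methoxy-3-methylphenyl}acetaldehyde | COc1cc(C)c(O[Si](C)(C)C(C)(C)C)c(CC=O)c1
F7 | step 3 | ethyl (2E)-4-{2-[(tert-butyldimethylsilyl)oxy]-5-methoxy-3-methylphenyl}-2-methylbut-2-enoate | COc1cc(C)c(O[Si](C)(C)C(C)(C)C)c(C/C=C(\C)C(=O)OCC)c1
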